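Everything rests on disconnecting ring C (the pyran ring) of the top unit at the bonds O-1/C-2 and C-3/C-4. The half holding O-1, C-8a, C-4a and C-4 is an ortho-quinone methide of ring A whose C-4 carries C-8 of the lower trimer; the other half is a (Z)-2-arylvinyl acetate. A chiral phosphoric acid catalysed oxa-Diels–Alder reaction closes the ring and sets C-2, C-3 and C-4 in one operation. Its precursor is a 2-hydroxybenzhydrol built on C-8 of the benzylated epicatechin trimer, which comes from (−)-epicatechin by two 4β→8 couplings. Methanolysis and hydrogenolysis finish the synthesis.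

Key step: step 10

Remark on conventions: flavan numbering is used, with locants written as C-2, C-3, C-4, C-8 and O-1. The units are numbered 1 (top) to 4 (bottom, the unit whose C-4 is a CH2 group). Bn = benzyl. "4β" means 3,4-trans to the 3-oxygen in a 2,3-cis (epicatechin) unit. "Dimer", "trimer" and "tetramer" mean the all-(4β→8)-linked epicatechin oligomers; the tetramer is the target.

Assumption: the enantiomer of the phosphoric acid used in step 10 is taken to be the one that directs the alkene to the face of the quinone methide giving the natural configuration of unit 1; this enantiomer is assigned by a test reaction.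

Step 1
Reactants: 1 (−)-epicatechin
Product: 2 (2R,3R)-5,7,3',4'-tetra-O-benzylepicatechin
Conditions: BnBr (4.4 equiv), K2CO3, DMF, 0 °C to rt
Reagents that add atoms: benzyl bromide, BrCc1ccccc1
Why: Williamson ether synthesis in which carbonate deprotonates only the four phenols, so the secondary 3-OH stays free and C-2 and C-3 are untouched.

Step 2
Reactants: 2 (2R,3R)-5,7,3',4'-tetra-O-benzylepicatechin
Product: 3 4β-(2-ethoxyethoxy)-5,7,3',4'-tetra-O-benzylepicatechin (2,3-cis-3,4-trans)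
Conditions: DDQ (2 equiv), 2-ethoxyethanol, CH2Cl2, rt
Reagents that add atoms: 2-ethoxyethanol, CCOCCO
Why: DDQ benzylic oxidation abstracts hydride from C-4 to a cation stabilised by ring A, and the alcohol should add anti to the 3-OH and 2-aryl groups to give the 3,4-trans ether.

Step 3
Reactants: 2 (2R,3R)-5,7,3',4'-tetra-O-benzylepicatechin (4 equiv); 3 4β-(2-ethoxyethoxy)-5,7,3',4'-tetra-O-benzylepicatechin
Product: 4 octa-O-benzyl epicatechin-(4β→8)-epicatechin (the benzylated dimer: two tetra-O-benzylepicatechin units joined from C-4 to C-8, both 3-OH free)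
Conditions: Me3SiOTf (cat.), CH2Cl2, −78 °C; Et3N quench
Reagents that add atoms: none
Why: Lewis acid promoted Friedel–Crafts alkylation in which C-8 of 2 attacks the C-4 cation of 3 anti to its 3-OH and 2-aryl groups, setting 4β, while the excess of 2 suppresses further chain growth.

Step 4
Reactants: 3 4β-(2-ethoxyethoxy)-5,7,3',4'-tetra-O-benzylepicatechin
Product: 5 8-bromo-4β-(2-ethoxyethoxy)-5,7,3',4'-tetra-O-benzylepicatechin
Conditions: NBS (1.0 equiv), NaHCO3, CH2Cl2, −30 °C
Reagents that add atoms: N-bromosuccinimide, O=C1CCC(=O)N1Br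
Why: Electrophilic aromatic bromination should occur at C-8, the most activated and least hindered position of ring A, and the bromine both blocks self-condensation and serves as the later metalation handle.

Step 5
Reactants: 4 octa-O-benzyl epicatechin-(4β→8)-epicatechin (1.5 equiv); 5 8-bromo-4β-(2-ethoxyethoxy)-5,7,3',4'-tetra-O-benzylepicatechin
Product: 6 8-bromo-dodeca-O-benzyl trimer (epicatechin-(4β→8)-epicatechin-(4β→8)-epicatechin, all twelve phenols benzylated, three free 3-OH, bromine at C-8 of the top unit)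
Conditions: Me3SiOTf (cat.), CH2Cl2, −78 °C; Et3N quench
Reagents that add atoms: none
Why: The same Friedel–Crafts coupling, in which the free C-8 of the upper unit of 4 attacks the C-4 cation of 5 anti to its 3-OH to set 4β, and 5 cannot self-condense because its own C-8 is brominated.

Step 6
Reactants: 7 2,4,6-trihydroxybenzaldehyde
Product: 8 2-hydroxy-4,6-bis(benzyloxy)benzaldehyde
Conditions: BnBr (2.1 equiv), K2CO3, DMF, rt
Reagents that add atoms: benzyl bromide, BrCc1ccccc1
Why: Williamson etherification should stop at the dibenzyl ether because the remaining ortho-hydroxyl is hydrogen-bonded to the formyl group and is much less nucleophilic.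

Step 7
Reactants: 6 8-bromo-dodeca-O-benzyl trimer; 8 2-hydroxy-4,6-bis(benzyloxy)benzaldehyde
Product: 11 [2-hydroxy-4,6-bis(benzyloxy)phenyl][dodeca-O-benzyl trimer-8-yl]methanol (carbinol carbon on C-8 of the top unit; both carbinol epimers), via 8-lithio trimer trilithium alkoxide 9 (not isolated), via sodium 2-formylphenoxide 10 (not isolated)
Conditions: 6, MeLi (3.1 equiv), THF, −78 °C, then t-BuLi (2.1 equiv), −78 °C; 8 pretreated with NaH (1.0 equiv) in THF, added at −78 °C, then 0 °C; aqueous quench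
Reagents that add atoms: none
Why: Deprotonation of the three hydroxyls followed by bromine–lithium exchange should give the 8-aryllithium, whose 1,2-addition to the aldehyde (its acidic phenol masked as the sodium phenoxide) forms the benzhydrol; the new carbinol centre arises as both epimers, which is immaterial because it is planarised in step 10.

Step 8
Reactants: 12 3,4-bis(benzyloxy)benzaldehyde
Product: 13 4-ethynyl-1,2-bis(benzyloxy)benzene
Conditions: dimethyl (1-diazo-2-oxopropyl)phosphonate, K2CO3, MeOH, rt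
Reagents that add atoms: dimethyl (1-diazo-2-oxopropyl)phosphonate, CC(=O)C(=[N+]=[N-])P(=O)(OC)OC
Why: Seyferth–Gilbert homologation in the Ohira–Bestmann variant, in which the diazomethylphosphonate anion formed in situ olefinates the aldehyde and the diazoalkene loses dinitrogen with 1,2-hydrogen shift to the terminal alkyne.

Step 9
Reactants: 13 4-ethynyl-1,2-bis(benzyloxy)benzene
Product: 14 (Z)-2-[3,4-bis(benzyloxy)phenyl]ethenyl acetate
Conditions: AcOH (1.3 equiv), Ru(η3-CH2C(CH3)CH2)2(Ph2P(CH2)4PPh2) (2 mol%), toluene, 60 °C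
Reagents that add atoms: acetic acid, CC(=O)O
Why: Ruthenium-catalysed anti-Markovnikov addition of a carboxylic acid to a terminal alkyne, in which acetate attacks the α-carbon of a ruthenium vinylidene and protonolysis of the alkenyl–ruthenium bond should deliver the Z-enol ester.

Step 10
Reactants: 11 [2-hydroxy-4,6-bis(benzyloxy)phenyl][dodeca-O-benzyl trimer-8-yl]methanol; 14 (Z)-2-[3,4-bis(benzyloxy)phenyl]ethenyl acetate (3 equiv)
Product: 16 hexadeca-O-benzyl tetramer 3-O-acetate (acetate on C-3 of unit 1; unit 1 2,3-cis-3,4-trans), via ortho-quinone methide 15 (not isolated)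
Conditions: 3,3'-bis(2,4,6-triisopropylphenyl)-1,1'-binaphthyl-2,2'-diyl hydrogen phosphate (10 mol%, one enantiomer), 4 Å molecular sieves, toluene, 0 °C to rt
Reagents that add atoms: none
Why: The phosphoric acid dehydrates 11 to the hydrogen-bonded, ion-paired ortho-quinone methide 15, whose heterodiene (O-1, C-8a, C-4a, C-4) undergoes an asynchronous inverse-electron-demand oxa-Diels–Alder reaction with 14, the acetoxy-bearing alkene carbon bonding to the methide carbon (bond C-3 to C-4) and the quinone methide oxygen to the benzylic carbon (bond O-1 to C-2), while the molecular sieves take up the water set free. The closest known reaction type is the Brønsted acid catalysed [4+2] cycloaddition of ortho-quinone methides generated from 2-hydroxybenzhydrols with electron-rich styrenes, which gives 2,4-diarylchromans. Ring C of unit 1 is closed by intermolecular [4+2] cycloaddition, four ring atoms coming from the quinone methide and two from the alkene. C-2 and C-3 become cis because the Z-alkene adds suprafacially; C-4 becomes trans to both because the 5-benzyloxy group forces the aryl group on the methide carbon to the side of the quinone methide oxygen, so that endo approach of the 2-aryl group places the two aryl groups trans; the absolute sense at all three centres is set by the chiral phosphate, which blocks one face of the quinone methide. The step needs regioselectivity, secured by the para-benzyloxy group of ring B, which makes the alkene react as a styrene while the acetoxy group is only a weak donor; it also needs chemoselectivity in ring closure, secured because the quinone methide oxygen is the only free phenolic oxygen, all others being benzyl ethers and the secondary 3-OH groups adding only reversibly.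

Step 11
Reactants: 16 hexadeca-O-benzyl tetramer 3-O-acetate
Product: 17 hexadeca-O-benzyl tetramer (sixteen phenolic benzyl ethers, four free 3-OH)
Conditions: K2CO3 (0.3 equiv), MeOH/THF, rt
Reagents that add atoms: none
Why: Base-catalysed transesterification (Zemplén-type methanolysis) removes the single acetate, while benzyl ethers, interflavan bonds and all stereocentres are inert to methoxide at room temperature.

Step 12
Reactants: 17 hexadeca-O-benzyl tetramer
Product: 18 epicatechin-(4β→8)-epicatechin-(4β→8)-epicatechin-(4β→8)-epicatechin (the target tetramer)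
Conditions: hydrogen (1 atm), Pd(OH)2/C, THF/MeOH/water, rt
Reagents that add atoms: none
Why: Catalytic hydrogenolysis cleaves the sixteen benzyl ethers under neutral conditions that should leave the acid- and base-sensitive interflavan bonds and the twelve stereocentres unchanged.

Compound list
1 | (−)-epicatechin | Oc1cc(O)c2c(c1)O[C@H](c1ccc(O)c(O)c1)[C@H](O)C2 | starting material
2 | (2R,3R)-5,7,3',4'-tetra-O-benzylepicatechin | c3ccccc3COc1cc(OCc3ccccc3)c2c(c1)O[C@H](c1ccc(OCc3ccccc3)c(OCc3ccccc3)c1)[C@H](O)C2 | intermediate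
3 | 4β-(2-ethoxyethoxy)-5,7,3',4'-tetra-O-benzylepicatechin | c3ccccc3COc1cc(OCc3ccccc3)c2c(c1)O[C@H](c1ccc(OCc3ccccc3)c(OCc3ccccc3)c1)[C@H](O)[C@H]2OCCOCC | intermediate
4 | octa-O-benzyl epicatechin-(4β→8)-epicatechin (benzylated dimer) | c3ccccc3COc1cc(OCc3ccccc3)c2c(c1)O[C@H](c1ccc(OCc3ccccc3)c(OCc3ccccc3)c1)[C@H](O)[C@H]2c1c(OCc3ccccc3)cc(OCc3ccccc3)c2c1O[C@H](c1ccc(OCc3ccccc3)c(OCc3ccccc3)c1)[C@H](O)C2 | intermediate
5 | 8-bromo-4β-(2-ethoxyethoxy)-5,7,3',4'-tetra-O-benzylepicatechin | c3ccccc3COc1cc(OCc3ccccc3)c2c(c1Br)O[C@H](c1ccc(OCc3ccccc3)c(OCc3ccccc3)c1)[C@H](O)[C@H]2OCCOCC | intermediate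
6 | 8-bromo-dodeca-O-benzyl trimer (bromine at C-8 of the top unit) | c3ccccc3COc1cc(OCc3ccccc3)c2c(c1Br)O[C@H](c1ccc(OCc3ccccc3)c(OCc3ccccc3)c1)[C@H](O)[C@H]2c1c(OCc3ccccc3)cc(OCc3ccccc3)c2c1O[C@H](c1ccc(OCc3ccccc3)c(OCc3ccccc3)c1)[C@H](O)[C@H]2c1c(OCc3ccccc3)cc(OCc3ccccc3)c2c1O[C@H](c1ccc(OCc3ccccc3)c(OCc3ccccc3)c1)[C@H](O)C2 | intermediate
7 | 2,4,6-trihydroxybenzaldehyde | O=Cc1c(O)cc(O)cc1O | starting material
8 | 2-hydroxy-4,6-bis(benzyloxy)benzaldehyde | O=Cc1c(O)cc(OCc3ccccc3)cc1OCc3ccccc3 | intermediate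
9 | 8-lithio dodeca-O-benzyl trimer trilithium alkoxide | c3ccccc3COc1cc(OCc3ccccc3)c2c(c1[Li])O[C@H](c1ccc(OCc3ccccc3)c(OCc3ccccc3)c1)[C@H](O[Li])[C@H]2c1c(OCc3ccccc3)cc(OCc3ccccc3)c2c1O[C@H](c1ccc(OCc3ccccc3)c(OCc3ccccc3)c1)[C@H](O[Li])[C@H]2c1c(OCc3ccccc3)cc(OCc3ccccc3)c2c1O[C@H](c1ccc(OCc3ccccc3)c(OCc3ccccc3)c1)[C@H](O[Li])C2 | intermediate
10 | sodium 3,5-bis(benzyloxy)-2-formylphenoxide | [Na+].[O-]c1cc(OCc3ccccc3)cc(OCc3ccccc3)c1C=O | intermediate
11 | [2-hydroxy-4,6-bis(benzyloxy)phenyl][dodeca-O-benzyl trimer-8-yl]methanol (both carbinol epimers) | c3ccccc3COc1cc(OCc3ccccc3)c2c(c1C(O)c1c(O)cc(OCc3ccccc3)cc1OCc3ccccc3)O[C@H](c1ccc(OCc3ccccc3)c(OCc3ccccc3)c1)[C@H](O)[C@H]2c1c(OCc3ccccc3)cc(OCc3ccccc3)c2c1O[C@H](c1ccc(OCc3ccccc3)c(OCc3ccccc3)c1)[C@H](O)[C@H]2c1c(OCc3ccccc3)cc(OCc3ccccc3)c2c1O[C@H](c1ccc(OCc3ccccc3)c(OCc3ccccc3)c1)[C@H](O)C2 | intermediate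
12 | 3,4-bis(benzyloxy)benzaldehyde | O=Cc1ccc(OCc3ccccc3)c(OCc3ccccc3)c1 | starting material
13 | 4-ethynyl-1,2-bis(benzyloxy)benzene | C#Cc1ccc(OCc3ccccc3)c(OCc3ccccc3)c1 | intermediate
14 | (Z)-2-[3,4-bis(benzyloxy)phenyl]ethenyl acetate | CC(=O)O/C=C\c1ccc(OCc3ccccc3)c(OCc3ccccc3)c1 | intermediate
15 | ortho-quinone methide: 3,5-bis(benzyloxy)-6-[(dodeca-O-benzyl trimer-8-yl)methylidene]cyclohexa-2,4-dien-1-one | O=C1C=C(OCc3ccccc3)C=C(OCc3ccccc3)C1=Cc1c(OCc3ccccc3)cc(OCc3ccccc3)c2c1O[C@H](c1ccc(OCc3ccccc3)c(OCc3ccccc3)c1)[C@H](O)[C@H]2c1c(OCc3ccccc3)cc(OCc3ccccc3)c2c1O[C@H](c1ccc(OCc3ccccc3)c(OCc3ccccc3)c1)[C@H](O)[C@H]2c1c(OCc3ccccc3)cc(OCc3ccccc3)c2c1O[C@H](c1ccc(OCc3ccccc3)c(OCc3ccccc3)c1)[C@H](O)C2 | intermediate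
16 | hexadeca-O-benzyl tetramer 3-O-acetate (acetate on unit 1) | c3ccccc3COc1cc(OCc3ccccc3)c2c(c1)O[C@H](c1ccc(OCc3ccccc3)c(OCc3ccccc3)c1)[C@H](OC(C)=O)[C@H]2c1c(OCc3ccccc3)cc(OCc3ccccc3)c2c1O[C@H](c1ccc(OCc3ccccc3)c(OCc3ccccc3)c1)[C@H](O)[C@H]2c1c(OCc3ccccc3)cc(OCc3ccccc3)c2c1O[C@H](c1ccc(OCc3ccccc3)c(OCc3ccccc3)c1)[C@H](O)[C@H]2c1c(OCc3ccccc3)cc(OCc3ccccc3)c2c1O[C@H](c1ccc(OCc3ccccc3)c(OCc3ccccc3)c1)[C@H](O)C2 | intermediate
17 | hexadeca-O-benzyl tetramer | c3ccccc3COc1cc(OCc3ccccc3)c2c(c1)O[C@H](c1ccc(OCc3ccccc3)c(OCc3ccccc3)c1)[C@H](O)[C@H]2c1c(OCc3ccccc3)cc(OCc3ccccc3)c2c1O[C@H](c1ccc(OCc3ccccc3)c(OCc3ccccc3)c1)[C@H](O)[C@H]2c1c(OCc3ccccc3)cc(OCc3ccccc3)c2c1O[C@H](c1ccc(OCc3ccccc3)c(OCc3ccccc3)c1)[C@H](O)[C@H]2c1c(OCc3ccccc3)cc(OCc3ccccc3)c2c1O[C@H](c1ccc(OCc3ccccc3)c(OCc3ccccc3)c1)[C@H](O)C2 | intermediate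
18 | epicatechin-(4β→8)-epicatechin-(4β→8)-epicatechin-(4β→8)-epicatechin (the target tetramer) | Oc1cc(O)c2c(c1)O[C@H](c1ccc(O)c(O)c1)[C@H](O)[C@H]2c1c(O)cc(O)c2c1O[C@H](c1ccc(O)c(O)c1)[C@H](O)[C@H]2c1c(O)cc(O)c2c1O[C@H](c1ccc(O)c(O)c1)[C@H](O)[C@H]2c1c(O)cc(O)c2c1O[C@H](c1ccc(O)c(O)c1)[C@H](O)C2 | target

Total step count: 12. Longest linear sequence: 8 steps (1 → 2 → 3 → 4 → 6 → 11 → 16 → 17 → 18, through steps 1, 2, 3, 5, 7, 10, 11 and 12).

Steps most likely to fail

Step 10. The chiral phosphate may fail to override the weak facial bias of the trimer, giving poor facial selectivity. The cycloaddition may also turn stepwise, so that bond rotation in the benzylic cation erodes the 2,3-cis relationship, or it may be slow at the crowded methide carbon. The fallback uses the established cation–arene coupling, sets out from 6 and comes back at 17. Compound 6 would be converted into the lithiated species 9 exactly as in step 7 and protonated with MeOH to give the dodeca-O-benzyl epicatechin trimer F1. F1, used in excess, would then be coupled with 3 (Me3SiOTf cat., CH2Cl2, −78 °C). C-8 of its top unit should attack the C-4 cation anti to the 3-OH and give 17 directly, after which step 12 follows.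

Step 7. The aryllithium may be protonated by incompletely deprotonated hydroxyls, or its addition to the electron-rich, doubly ortho-substituted phenoxide aldehyde may stall. The fallback masks every acidic proton so that a simple mono-lithium species reacts with a neutral aldehyde; it sets out from 6 and 8 and comes back at 11. The three 3-OH groups of 6 would be silylated (tert-butyldimethylsilyl triflate, 2,6-lutidine, CH2Cl2) to the tris(tert-butyldimethylsilyl) ether of the bromotrimer F2. Aldehyde 8 would be silylated (tert-butyldimethylsilyl chloride, imidazole, DMF) to 2-(tert-butyldimethylsilyloxy)-4,6-bis(benzyloxy)benzaldehyde F3. Bromine–lithium exchange on F2 (t-BuLi, THF, −78 °C) would give the 8-lithiated tris-silyl trimer F4, which would add to F3 to give the tetrasilylated benzhydrol F5. Silyl migration between the phenolic and carbinol oxygens is immaterial. Bu4NF/AcOH in THF would remove all four silyl groups to give 11.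

Step 4. Traces of HBr may ionise the acetal at C-4 and trigger self-condensation, or bromination may occur competitively at C-6. The fallback inverts the order of bromination and oxidation at C-4; it sets out from 2 and comes back at 5. Compound 2 would be brominated (NBS, CH2Cl2, −78 to 0 °C) to 8-bromo-5,7,3',4'-tetra-O-benzylepicatechin F6. F6 would then be oxidised with DDQ in the presence of 2-ethoxyethanol as in step 2 to give 5.

Further compounds
F1 | step 10 | dodeca-O-benzyl epicatechin trimer | c3ccccc3COc1cc(OCc3ccccc3)c2c(c1)O[C@H](c1ccc(OCc3ccccc3)c(OCc3ccccc3)c1)[C@H](O)[C@H]2c1c(OCc3ccccc3)cc(OCc3ccccc3)c2c1O[C@H](c1ccc(OCc3ccccc3)c(OCc3ccccc3)c1)[C@H](O)[C@H]2c1c(OCc3ccccc3)cc(OCc3ccccc3)c2c1O[C@H](c1ccc(OCc3ccccc3)c(OCc3ccccc3)c1)[C@H](O)C2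
F2 | step 7 | 8-bromo-dodeca-O-benzyl trimer tris(tert-butyldimethylsilyl) ether | c3ccccc3COc1cc(OCc3ccccc3)c2c(c1Br)O[C@H](c1ccc(OCc3ccccc3)c(OCc3ccccc3)c1)[C@H](O[Si](C)(C)C(C)(C)C)[C@H]2c1c(OCc3ccccc3)cc(OCc3ccccc3)c2c1O[C@H](c1ccc(OCc3ccccc3)c(OCc3ccccc3)c1)[C@H](O[Si](C)(C)C(C)(C)C)[C@H]2c1c(OCc3ccccc3)cc(OCc3ccccc3)c2c1O[C@H](c1ccc(OCc3ccccc3)c(OCc3ccccc3)c1)[C@H](O[Si](C)(C)C(C)(C)C)C2
F3 | step 7 | 2-(tert-butyldimethylsilyloxy)-4,6-bis(benzyloxy)benzaldehyde | O=Cc1c(O[Si](C)(C)C(C)(C)C)cc(OCc3ccccc3)cc1OCc3ccccc3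
F4 | step 7 | 8-lithiated dodeca-O-benzyl trimer tris(tert-butyldimethylsilyl) ether | c3ccccc3COc1cc(OCc3ccccc3)c2c(c1[Li])O[C@H](c1ccc(OCc3ccccc3)c(OCc3ccccc3)c1)[C@H](O[Si](C)(C)C(C)(C)C)[C@H]2c1c(OCc3ccccc3)cc(OCc3ccccc3)c2c1O[C@H](c1ccc(OCc3ccccc3)c(OCc3ccccc3)c1)[C@H](O[Si](C)(C)C(C)(C)C)[C@H]2c1c(OCc3ccccc3)cc(OCc3ccccc3)c2c1O[C@H](c1ccc(OCc3ccccc3)c(OCc3ccccc3)c1)[C@H](O[Si](C)(C)C(C)(C)C)C2
F5 | step 7 | tetrasilylated benzhydrol (phenol and three 3-OH as tert-butyldimethylsilyl ethers, both carbinol epimers) | c3ccccc3COc1cc(OCc3ccccc3)c2c(c1C(O)c1c(O[Si](C)(C)C(C)(C)C)cc(OCc3ccccc3)cc1OCc3ccccc3)O[C@H](c1ccc(OCc3ccccc3)c(OCc3ccccc3)c1)[C@H](O[Si](C)(C)C(C)(C)C)[C@H]2c1c(OCc3ccccc3)cc(OCc3ccccc3)c2c1O[C@H](c1ccc(OCc3ccccc3)c(OCc3ccccc3)c1)[C@H](O[Si](C)(C)C(C)(C)C)[C@H]2c1c(OCc3ccccc3)cc(OCc3ccccc3)c2c1O[C@H](c1ccc(OCc3ccccc3)c(OCc3ccccc3)c1)[C@H](O[Si](C)(C)C(C)(C)C)C2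
F6 | step 4 | 8-bromo-5,7,3',4'-tetra-O-benzylepicatechin | c3ccccc3COc1cc(OCc3ccccc3)c2c(c1Br)O[C@H](c1ccc(OCc3ccccc3)c(OCc3ccccc3)c1)[C@H](O)C2
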